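**Retrosynthetic overview**
1. Half-malonate C–O bond: the target comes from the free C20 allylic alcohol and Meldrum's acid in the last step, with no protecting group.
2. C8–C9 bond (nonadienyl numbering): α-sulfonyl carbanion of (S)-γ-cyclogeranyl phenyl sulfone plus (2E,6E)-8-bromogeranyl acetate. Both E-alkenes are bought with geranyl acetate, and the sulfonyl group is then removed reductively.
3. The exocyclic C=CH2 comes from the ring ketone by a non-basic methylenation.
4. Key step: the ring bond C(=O)–C*H comes from an acyclic ω-formyl (E)-vinyl sulfone. A chiral triazolylidene turns the aldehyde carbon into an acyl anion equivalent that attacks the likewise electrophilic β-carbon. The only ring (six-membered) and the only stereocentre arise in this one step.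
5. The acyclic precursor comes from 2,2-dimethylpent-4-enal by Horner–Wadsworth–Emmons olefination and linear hydroformylation.

Assumption: the (5aS,10bR) catalyst is taken to deliver the acyl carbon to the Re face of C6 of 5, by analogy with its known cyclisations. This is checked on 8 by chiral HPLC and rotation. If the sense is opposite, the equally available (5aR,10bS) salt is used with nothing else changed.

**Step 1**
Reactants: 1 2,2-dimethylpent-4-enal; 2 diethyl [(phenylsulfonyl)methyl]phosphonate
Product: 4 (E)-[(3,3-dimethylhexa-1,5-dien-1-yl)sulfonyl]benzene, via sodium phosphonate carbanion 3 (not isolated)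
Conditions: NaH, THF, 0 °C; then 1, 0 °C to rt
Reagents that add atoms: none
Why: Horner–Wadsworth–Emmons olefination, in which the sulfonyl-stabilised anion 3 adds reversibly to the non-enolisable neopentyl aldehyde and collapses to the E-vinyl sulfone, the remote terminal alkene being inert.

**Step 2**
Reactants: 4 (E)-[(3,3-dimethylhexa-1,5-dien-1-yl)sulfonyl]benzene
Product: 5 (E)-5,5-dimethyl-7-(phenylsulfonyl)hept-6-enal
Conditions: Rh(acac)(CO)2 (1 mol%), 4,5-bis(diphenylphosphino)-9,9-dimethylxanthene (3 mol%), CO/H2 (1:1, 20 bar), toluene, 70 °C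
Reagents that add atoms: carbon monoxide, [C-]#[O+]
Why: Linear-selective rhodium-catalysed hydroformylation, in which the wide-bite-angle diphosphine puts the formyl group on the terminal carbon of the monosubstituted alkene, while the 1,2-disubstituted vinyl sulfone flanked by a tert-alkyl group is too hindered to compete.

**Step 3 (key step)**
Reactants: 5 (E)-5,5-dimethyl-7-(phenylsulfonyl)hept-6-enal
Product: 7 (2S)-3,3-dimethyl-2-[(phenylsulfonyl)methyl]cyclohexan-1-one, via Breslow enaminol 6 (not isolated)
Conditions: (5aS,10bR)-2-(pentafluorophenyl)-5a,10b-dihydro-4H,6H-indeno[2,1-b][1,2,4]triazolo[4,3-d][1,4]oxazin-2-ium tetrafluoroborate (20 mol%), KN(SiMe3)2 (18 mol%), toluene (0.02 M), 25 °C, argon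
Reagents that add atoms: none
Why: Proposed new method: the free triazolylidene adds to the aldehyde and a proton shift gives Breslow enaminol 6, an acyl anion equivalent whose former carbonyl carbon attacks the β-carbon of the vinyl sulfone in a 6-exo-trig closure helped by the Thorpe–Ingold effect of the gem-dimethyl group; proton transfer and loss of the carbene give 7, the indane wall of the catalyst exposing the Re face of C6 and so setting C2 as S; the closest known reaction types are the asymmetric intramolecular Stetter reaction of aliphatic aldehydes onto enoates, β,β-disubstituted enoates and vinylphosphonates with this catalyst family and the achiral intermolecular Stetter reaction onto vinyl sulfones; base is kept below the catalyst loading so that the β-sulfonyl ketone neither epimerises nor loses sulfinate.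

**Step 4**
Reactants: 7 (2S)-3,3-dimethyl-2-[(phenylsulfonyl)methyl]cyclohexan-1-one
Product: 8 ({[(1S)-2,2-dimethyl-6-methylidenecyclohexyl]methyl}sulfonyl)benzene, the (S)-γ-cyclogeranyl phenyl sulfone
Conditions: Zn, CH2Br2, TiCl4, THF, −40 to 5 °C (reagent pre-formed); then 7, CH2Cl2, 0 °C to rt
Reagents that add atoms: dibromomethane, BrCBr
Why: Takai–Lombardo methylenation, whose non-basic gem-dimetallic CH2 reagent adds to the ketone and expels metal oxide without enolate formation, so the α-stereocentre is kept (still S), no sulfinate is lost by E1cB, and the sulfone is untouched.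

**Step 5**
Reactants: 9 geranyl acetate, (2E)-3,7-dimethylocta-2,6-dien-1-yl acetate
Product: 10 (2E,6E)-8-hydroxy-3,7-dimethylocta-2,6-dien-1-yl acetate
Conditions: SeO2 (10 mol%), t-BuOOH (3 equiv), 2-hydroxybenzoic acid (10 mol%), CH2Cl2, rt
Reagents that add atoms: tert-butyl hydroperoxide, CC(C)(C)OO; selenium dioxide, O=[Se]=O
Why: Catalytic SeO2 allylic oxidation (ene reaction followed by [2,3]-sigmatropic shift) attacks the more electron-rich terminal alkene remote from the acetate and oxidises only its E-methyl group, the minor enal by-product being removed by chromatography.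

**Step 6**
Reactants: 10 (2E,6E)-8-hydroxy-3,7-dimethylocta-2,6-dien-1-yl acetate
Product: 11 (2E,6E)-8-bromo-3,7-dimethylocta-2,6-dien-1-yl acetate
Conditions: CBr4, PPh3, CH2Cl2, 0 °C
Reagents that add atoms: tetrabromomethane, BrC(Br)(Br)Br
Why: Appel reaction, an SN2 displacement of the alkoxyphosphonium ion at the primary allylic carbon under neutral conditions that leaves both E-alkenes and the acetate unchanged.

**Step 7**
Reactants: 8 (S)-γ-cyclogeranyl phenyl sulfone; 11 (2E,6E)-8-bromo-3,7-dimethylocta-2,6-dien-1-yl acetate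
Product: 13 (2E,6E)-9-[(1S)-2,2-dimethyl-6-methylidenecyclohexyl]-3,7-dimethyl-9-(phenylsulfonyl)nona-2,6-dien-1-yl acetate (mixture of C9 epimers), via lithiated sulfone 12 (not isolated)
Conditions: n-BuLi (1.05 equiv), THF–N,N'-dimethylpropyleneurea, −78 °C; then 11, −78 to −40 °C
Reagents that add atoms: none
Why: Sulfone carbanion alkylation, in which SN2 attack on the primary allylic bromide at −78 °C is much faster than attack on the acetate (as in the industrial sulfone route to vitamin A acetate); the ring stereocentre lies β to the carbanion and is untouched, and the new sulfonyl-bearing centre is erased in the next step.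

**Step 8**
Reactants: 13 coupled sulfone acetate
Product: 15 (2E,6E)-9-[(1S)-2,2-dimethyl-6-methylidenecyclohexyl]-3,7-dimethylnona-2,6-dien-1-ol, via desulfonylated acetate 14 (not isolated)
Conditions: Na/Hg (6% Na), MeOH–THF, −10 °C to rt
Reagents that add atoms: none
Why: Reductive desulfonylation by electron transfer cleaves the alkyl C–S bond without touching the isolated alkenes or the stereocentre, and the NaOMe generated then removes the acetate by transesterification in the same flask.

**Step 9**
Reactants: 15 C20 allylic alcohol; 16 Meldrum's acid (2,2-dimethyl-1,3-dioxane-4,6-dione)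
Product: 17 3-{[(2E,6E)-9-[(1S)-2,2-dimethyl-6-methylidenecyclohexyl]-3,7-dimethylnona-2,6-dien-1-yl]oxy}-3-oxopropanoic acid (target)
Conditions: toluene, 85 °C
Reagents that add atoms: none
Why: Acylative ring opening of Meldrum's acid by the alcohol with loss of acetone gives the malonic half ester directly, at a temperature below decarboxylation and at an acidity too low to isomerise the exocyclic alkene or ionise the allylic ester.

**Compound list**
1 | 2,2-dimethylpent-4-enal | C=CCC(C)(C)C=O | starting material
2 | diethyl [(phenylsulfonyl)methyl]phosphonate | CCOP(=O)(CS(=O)(=O)c1ccccc1)OCC | starting material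
3 | sodium salt of the carbanion of 2 (not isolated) | CCOP(=O)([CH-]S(=O)(=O)c1ccccc1)OCC.[Na+] | intermediate
4 | (E)-[(3,3-dimethylhexa-1,5-dien-1-yl)sulfonyl]benzene | C=CCC(C)(C)/C=C/S(=O)(=O)c1ccccc1 | intermediate
5 | (E)-5,5-dimethyl-7-(phenylsulfonyl)hept-6-enal | O=CCCCC(C)(C)/C=C/S(=O)(=O)c1ccccc1 | intermediate
6 | Breslow enaminol from 5 and the (5aS,10bR)-triazolylidene (not isolated) | OC(CCCC(C)(C)/C=C/S(=O)(=O)c1ccccc1)=C1N(c2c(F)c(F)c(F)c(F)c2F)N=C2CO[C@H]3Cc4ccccc4[C@H]3N12 | intermediate
7 | (2S)-3,3-dimethyl-2-[(phenylsulfonyl)methyl]cyclohexan-1-one | O=C1CCCC(C)(C)[C@@H]1CS(=O)(=O)c1ccccc1 | intermediate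
8 | ({[(1S)-2,2-dimethyl-6-methylidenecyclohexyl]methyl}sulfonyl)benzene | C=C1CCCC(C)(C)[C@@H]1CS(=O)(=O)c1ccccc1 | intermediate
9 | geranyl acetate | CC(C)=CCC/C(C)=C/COC(C)=O | starting material
10 | (2E,6E)-8-hydroxy-3,7-dimethylocta-2,6-dien-1-yl acetate | OC/C(C)=C/CC/C(C)=C/COC(C)=O | intermediate
11 | (2E,6E)-8-bromo-3,7-dimethylocta-2,6-dien-1-yl acetate | BrC/C(C)=C/CC/C(C)=C/COC(C)=O | intermediate
12 | α-lithiated sulfone from 8 (not isolated) | C=C1CCCC(C)(C)[C@@H]1C([Li])S(=O)(=O)c1ccccc1 | intermediate
13 | (2E,6E)-9-[(1S)-2,2-dimethyl-6-methylidenecyclohexyl]-3,7-dimethyl-9-(phenylsulfonyl)nona-2,6-dien-1-yl acetate, C9 epimers | C=C1CCCC(C)(C)[C@@H]1C(C/C(C)=C/CC/C(C)=C/COC(C)=O)S(=O)(=O)c1ccccc1 | intermediate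
14 | (2E,6E)-9-[(1S)-2,2-dimethyl-6-methylidenecyclohexyl]-3,7-dimethylnona-2,6-dien-1-yl acetate (not isolated) | C=C1CCCC(C)(C)[C@@H]1CC/C(C)=C/CC/C(C)=C/COC(C)=O | intermediate
15 | (2E,6E)-9-[(1S)-2,2-dimethyl-6-methylidenecyclohexyl]-3,7-dimethylnona-2,6-dien-1-ol | C=C1CCCC(C)(C)[C@@H]1CC/C(C)=C/CC/C(C)=C/CO | intermediate
16 | Meldrum's acid | CC1(C)OC(=O)CC(=O)O1 | starting material
17 | 3-{[(2E,6E)-9-[(1S)-2,2-dimethyl-6-methylidenecyclohexyl]-3,7-dimethylnona-2,6-dien-1-yl]oxy}-3-oxopropanoic acid | C=C1CCCC(C)(C)[C@@H]1CC/C(C)=C/CC/C(C)=C/COC(=O)CC(=O)O | target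

**Step count**
Total steps: 9. Longest linear sequence: 7 (steps 1, 2, 3, 4, 7, 8, 9).

**Three steps most likely to fail**

Step 3. The bulky enaminol may not reach the neopentyl β-carbon, or the ee may be low. The fallback sets out from 5 and comes back at 7.
- The carbonyl carbon stays the nucleophile but is generated by one-electron reduction. SmI2 (2.5 equiv) with t-BuOH in THF, −78 to 0 °C, makes the ketyl radical anion. It closes 6-exo onto the vinyl sulfone to give racemic trans-3,3-dimethyl-2-[(phenylsulfonyl)methyl]cyclohexan-1-ol F1.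
- Kinetic resolution with immobilised Candida antarctica lipase B and vinyl acetate in methyl tert-butyl ether follows the Kazlauskas rule. It leaves (1S,2S)-3,3-dimethyl-2-[(phenylsulfonyl)methyl]cyclohexan-1-ol F2 untouched. The other enantiomer becomes (1R,2R)-3,3-dimethyl-2-[(phenylsulfonyl)methyl]cyclohexyl acetate F3, which is removed by chromatography.
- Dess–Martin periodinane with NaHCO3 in CH2Cl2 oxidises F2 to 7.

Step 4. The β-sulfonyl ketone may enolise, lose sulfinate or racemise under the Lewis acidic titanium and zinc halides. The fallback sets out from 7 and comes back at 8.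
- A Peterson sequence separates addition from elimination. The weakly basic organocerium reagent from Me3SiCH2Li and CeCl3 (THF, −78 °C) adds to the ketone. The product is (2S)-3,3-dimethyl-2-[(phenylsulfonyl)methyl]-1-[(trimethylsilyl)methyl]cyclohexan-1-ol F4, which has no acidic α-carbonyl hydrogen left.
- Aqueous HF in MeCN at rt then eliminates the silyl and hydroxyl groups regiospecifically to the exocyclic alkene 8.

Step 7. The hindered, strongly basic carbanion may attack or deprotonate the acetate instead of displacing bromide. The fallback sets out from 11 and comes back at 15.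
- The ester is removed before the coupling and the oxygen is carried as its own alkoxide. i-Bu2AlH (2.2 equiv, CH2Cl2, −78 °C) reduces only the acetate to give (2E,6E)-8-bromo-3,7-dimethylocta-2,6-dien-1-ol F5.
- F5 is used at once and added at −78 °C to two equivalents of 12. One equivalent serves as base toward the hydroxyl group and is recovered as 8.
- The coupling product is (2E,6E)-9-[(1S)-2,2-dimethyl-6-methylidenecyclohexyl]-3,7-dimethyl-9-(phenylsulfonyl)nona-2,6-dien-1-ol F6. Na/Hg in MeOH converts it directly into 15.

**Further compounds**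
F1 | step 3 | racemic trans-3,3-dimethyl-2-[(phenylsulfonyl)methyl]cyclohexan-1-ol | O[C@H]1CCCC(C)(C)[C@@H]1CS(=O)(=O)c1ccccc1.O[C@@H]1CCCC(C)(C)[C@H]1CS(=O)(=O)c1ccccc1
F2 | step 3 | (1S,2S)-3,3-dimethyl-2-[(phenylsulfonyl)methyl]cyclohexan-1-ol | O[C@H]1CCCC(C)(C)[C@@H]1CS(=O)(=O)c1ccccc1
F3 | step 3 | (1R,2R)-3,3-dimethyl-2-[(phenylsulfonyl)methyl]cyclohexyl acetate | CC(=O)O[C@@H]1CCCC(C)(C)[C@H]1CS(=O)(=O)c1ccccc1
F4 | step 4 | (2S)-3,3-dimethyl-2-[(phenylsulfonyl)methyl]-1-[(trimethylsilyl)methyl]cyclohexan-1-ol, C1 epimers | C[Si](C)(C)CC1(O)CCCC(C)(C)[C@@H]1CS(=O)(=O)c1ccccc1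
F5 | step 7 | (2E,6E)-8-bromo-3,7-dimethylocta-2,6-dien-1-ol | BrC/C(C)=C/CC/C(C)=C/CO
F6 | step 7 | (2E,6E)-9-[(1S)-2,2-dimethyl-6-methylidenecyclohexyl]-3,7-dimethyl-9-(phenylsulfonyl)nona-2,6-dien-1-ol, C9 epimers | C=C1CCCC(C)(C)[C@@H]1C(C/C(C)=C/CC/C(C)=C/CO)S(=O)(=O)c1ccccc1
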